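If this flask is run again, the electrophile left reads the reacted part directly, and the dissolved nucleophile is the pool between the solid and the reaction.

electrophile 0.097 M; buffer base 1.00 equiv; buffer acid 0.100 equiv; solid nucleophile 0.950 equiv; time 15 h

    crystals ⇌ leaving group, rate k1*(cs1 - [leaving group]) while solid is left; crystals form when [leaving group] > cs1 (cs1 = 0.075 M, k1 = 0.217 min⁻¹)
    solid nucleophile ⇌ nucleophile, rate k2*(cs2 - [nucleophile]) while solid is left; crystals form when [nucleophile] > cs2 (cs2 = 0.060 M, k2 = 0.00170 min⁻¹)
    buffer acid ⇌ buffer base + acid, settled at all times (K3 = 4.0 × 10⁻¹⁰ M)
    electrophile + nucleophile → acid + target + leaving group (k4 = 0.0267 M⁻¹ min⁻¹)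
    protonated nucleophile ⇌ nucleophile + acid, settled at all times (K5 = 1.3 × 10⁻⁸ M)
    electrophile + target → side product (k6 = 9.20 × 10⁻⁴ M⁻¹ min⁻¹)

* part of the electrophile that has reacted at 15 h
* pH of the solution at 15 h

- acid is the free proton; pH is minus the decimal logarithm of its molar concentration
- percentages count the electrophile that a species holds: one side product counts as two
- leaving group is meant together with its crystals
- solid, in amounts per volume of the solution: solid nucleophile, crystals
- at the start none of the solid nucleophile is in solution
- run time (flask): 15 h

Solid nucleophile is the limiting reagent, at 0.0921 M against 0.097 M of electrophile, so the ledger follows one of its molecules. It dissolves with coefficient 0.00170 min⁻¹ towards the solubility 0.060 M. Once dissolved, it meets electrophile, a pseudo-first-order loss of 0.00259 min⁻¹ while the electrophile stays near its charge. The half-life of target against electrophile is 130 h and that of nucleophile is 4.5 h, so this ledger carries no side product. Feed and loss balance at 0.0238 M, the balance level of dissolved nucleophile: dissolving coefficient times solubility, over the sum of dissolving and loss coefficients. The pool approaches it with a lag of 3.89 h, the inverse of that sum.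

dissolved nucleophile at time t = level × (1 − exp(−t/lag))

electrophile left, as a fraction = exp(−step constant × level × (t − lag × (1 − exp(−t/lag))))

The ledger at 15 h then reads:

reacted: 0.0337 M, which is 34.7 % of the electrophile

dissolved: 0.0233 M

protonated: 4.91 × 10⁻⁴ M

still solid, by subtraction: 0.0347 M

Each reacted molecule frees one acid, which turns buffer base into buffer acid, so acid stands at 2.74 × 10⁻¹⁰ M, and minus its decimal logarithm is the pH. Leaving group equals the reacted entry and stays below its solubility, so crystals get no entry.

The forecast lies above this ledger at 37.5 % (34 % to 41 %) with pH 9.54 (9.48 to 9.6), on the ground that the reaction is “limited by slow dissolution of the nucleophile”.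

The simulation gives 37.3 % reacted and pH 9.55, which is 2.6 percentage points above the ledger, with acid at 2.84 × 10⁻¹⁰ M and dissolved nucleophile at 0.0271 M against the ledger's 0.0233 M. The neighbouring flask holds the same charges and is read at 10 h. The same two lines, with the same level and lag, give 21.7 % reacted there, and that flask shows 22.5 %. Its dissolved nucleophile comes out at 0.0220 M by hand and reads 0.0235 M.

(All constants were chosen freely; the run is a simulation.)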